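## Ret­rosynthetic overview

1. Presumed biogenesis copied: the dienol of a veratryl butenone (C6–C4) adds [4+2] across a methoxy-p-benzoquinone (C6) and the adduct is dehydrogenated; here the dienol is used as its O-methyl ether.
2. Diene: methyl (E)-3,4-dimethoxycinnamate 1 → ester C=O methylenation → 2-methoxydiene 2, so the future 6-OMe is already in place.
3. Key disconnection: C4a–C5 and C8–C8a at once, 2 + methoxy-1,4-benzoquinone 3 → cis adduct 4 → (same flask, double dehydrogenation via naphthalenediol 5) → target 6; regiochemistry comes from the matched polarisation of both partners.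
4. Ring order: aryl ring C and quinone ring A are bought; the central benzo ring B is the only ring made, and it is made last.

Assumption: the target has no stereocentre and no hindered biaryl axis (its SMILES carries no stereodescriptor), so it is made as the one achiral compound; numbering used is C1(=O), C2(OMe), C3(H), C4(=O), C6(OMe), C8(aryl).

## Route

Step 1
Reactants: 1 methyl (E)-3-(3,4-dimethoxyphenyl)prop-2-enoate
Product: 2 4-[(1E)-3-methoxybuta-1,3-dien-1-yl]-1,2-dimethoxybenzene
Conditions: Cp2Ti(μ-Cl)(μ-CH2)AlMe2 (Tebbe reagent, 1.2 equiv, 0.5 M in PhMe), pyridine (cat.), THF, −40 °C → rt, 1 h; 15% aq. NaOH at −10 °C; filtration through basic Al2O3 (hexane/Et2O, 1% Et3N); used at once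
Reagents that add atoms: Tebbe reagent Cp2Ti(μ-Cl)(μ-CH2)AlMe2, C[Al-]1(C)C[Ti](C2C=CC=C2)(C2C=CC=C2)[Cl+]1 (gives the CH2 carbon)
Why: Tebbe methylenation of an ester carbonyl, in which Cp2Ti=CH2 released by pyridine adds [2+2] to the C=O and the oxatitanacyclobutane collapses to the enol ether and Cp2TiO; the conjugated (E)-alkene and the aryl methyl ethers are untouched, no stereocentre is formed, and the diene now holds every methoxy group the target needs on that half.

Step 2
Reactants: 2 4-[(1E)-3-methoxybuta-1,3-dien-1-yl]-1,2-dimethoxybenzene; 3 2-methoxycyclohexa-2,5-diene-1,4-dione (methoxy-1,4-benzoquinone, 1.3 equiv)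
Product: 6 8-(3,4-dimethoxyphenyl)-2,6-dimethoxynaphthalene-1,4-dione, via cis-fused endo cycloadduct 4 (not isolated), via naphthalene-1,4-diol 5 (not isolated)
Conditions: PhMe (anhydrous), 60 °C, 16 h, dark; then DDQ (2.2 equiv), 0 °C → rt, 2 h; filter off DDQH2, aq. NaHCO3 wash
Reagents that add atoms: none
Why: Normal-demand Diels–Alder reaction followed by DDQ dehydrogenation: only the unsubstituted C5=C6 bond of 3 reacts, and because its C4 carbonyl is a deactivated vinylogous ester the C1 carbonyl polarises that bond, so the nucleophilic CH2 terminus of 2 (reinforced by both its 3-methoxy and 1-aryl groups) bonds to C5 and the aryl-bearing terminus to C6, which puts the aryl group peri to the carbonyl beside the quinone methoxy; DDQ then removes the doubly activated C8 hydride of 4 (benzylic and vinylogous to the enol ether oxygen), tautomerisation gives 5 with the enol ether kept as an aryl methyl ether, and the second equivalent oxidises 5 to 6, which erases the three stereocentres of 4 so none needs control.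

## Compound list

1 | methyl (E)-3-(3,4-dimethoxyphenyl)prop-2-enoate (methyl 3,4-dimethoxycinnamate) | COC(=O)/C=C/c1ccc(OC)c(OC)c1 | starting material
2 | 4-[(1E)-3-methoxybuta-1,3-dien-1-yl]-1,2-dimethoxybenzene | COC(=C)/C=C/c1ccc(OC)c(OC)c1 | intermediate
3 | 2-methoxycyclohexa-2,5-diene-1,4-dione (methoxy-1,4-benzoquinone) | COC1=CC(=O)C=CC1=O | starting material
4 | rac-(4aR,8S,8aS)-8-(3,4-dimethoxyphenyl)-2,6-dimethoxy-4a,5,8,8a-tetrahydronaphthalene-1,4-dione (endo adduct, H-4a, H-8 and H-8a on one face, one enantiomer drawn, not isolated) | COC1=CC(=O)[C@@H]2CC(OC)=C[C@H](c3ccc(OC)c(OC)c3)[C@@H]2C1=O | intermediate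
5 | 8-(3,4-dimethoxyphenyl)-2,6-dimethoxynaphthalene-1,4-diol (achiral, not isolated) | COc1cc(O)c2cc(OC)cc(-c3ccc(OC)c(OC)c3)c2c1O | intermediate
6 | 8-(3,4-dimethoxyphenyl)-2,6-dimethoxynaphthalene-1,4-dione (achiral) | COC1=CC(=O)c2cc(OC)cc(-c3ccc(OC)c(OC)c3)c2C1=O | target

## Step count and risks

Total step count: 2. Longest linear sequence: 2 (1 → 2 → 6; quinone 3 is bought).

The route has only two steps, so both are ranked, and step 2 is entered twice because its cycloaddition stage and its dehydrogenation stage can fail independently.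

**Risk 1 – step 2, cycloaddition stage.** The regiochemistry rests only on the electronic bias of 3. If it is poor, the 5-aryl-2,7-dimethoxy isomer contaminates the product. The fallback sets out from diene 2 and comes back to the route at naphthalenediol 5. The dienophile is changed to one whose halogen fixes the orientation and leaves as HBr. Purchased 5-bromovanillin F1 undergoes Dakin oxidation (H2O2, aq. NaOH, then acid) to 2-bromo-6-methoxybenzene-1,4-diol F2, which NaIO4 in water/CH2Cl2 oxidises to 2-bromo-6-methoxycyclohexa-2,5-diene-1,4-dione F3. Diene 2 adds to the bromine-bearing double bond of F3 in PhMe at rt, its CH2 terminus going to the unhalogenated carbon, to give the bromo cycloadduct F4. Et3N removes HBr to give the 5,8-dihydronaphthoquinone F5, which tautomerises under the same base to 5. One equivalent of DDQ (or air) then gives 6.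

**Risk 2 – step 2, dehydrogenation stage.** DDQ and the DDQH2 it forms may cleave the enol ether or give a mixture of oxidation levels. The fallback sets out from cycloadduct 4 (made as in step 2, before DDQ is added) and comes back at target 6. The enol ether is given up on purpose and the methyl group is put back last. Treatment with 1 M HCl in THF at rt hydrolyses and enolises 4 to the hydroquinone β-tetralone F6. Aerobic oxidation (O2, K2CO3, MeOH, rt, then acid) aromatises it through its enol to 8-(3,4-dimethoxyphenyl)-6-hydroxy-2-methoxynaphthalene-1,4-dione F7. MeI with K2CO3 in acetone under reflux then gives 6.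

**Risk 3 – step 1.** The methylenation may be incomplete, or the acid-labile diene 2 may be lost on isolation. Because this is the first step, the fallback replaces starting material 1 rather than setting out from it, and it comes back at diene 2. The diene is made by elimination from a ketal instead of carbonyl methylenation. Purchased (E)-4-(3,4-dimethoxyphenyl)but-3-en-2-one F8 is converted with HC(OMe)3, MeOH and cat. TsOH at rt into its dimethyl ketal F9. TMSOTf with iPr2NEt in CH2Cl2 (−20 °C → rt) eliminates methanol toward the methyl group, the only side that can eliminate, to give 2 under non-aqueous basic conditions.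

## Further compounds

F1 | step 2 | 5-bromovanillin (3-bromo-4-hydroxy-5-methoxybenzaldehyde, purchased) | COc1cc(C=O)cc(Br)c1O
F2 | step 2 | 2-bromo-6-methoxybenzene-1,4-diol | COc1cc(O)cc(Br)c1O
F3 | step 2 | 2-bromo-6-methoxycyclohexa-2,5-diene-1,4-dione | COC1=CC(=O)C=C(Br)C1=O
F4 | step 2 | rac-8a-bromo-8-(3,4-dimethoxyphenyl)-2,6-dimethoxy-4a,5,8,8a-tetrahydronaphthalene-1,4-dione (Br, H-4a and H-8 on one face, one enantiomer drawn) | COC1=CC(=O)[C@@H]2CC(OC)=C[C@H](c3ccc(OC)c(OC)c3)[C@]2(Br)C1=O
F5 | step 2 | rac-8-(3,4-dimethoxyphenyl)-2,6-dimethoxy-5,8-dihydronaphthalene-1,4-dione (one enantiomer drawn) | COC1=CC(=O)C2=C([C@@H](c3ccc(OC)c(OC)c3)C=C(OC)C2)C1=O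
F6 | step 2 | rac-4-(3,4-dimethoxyphenyl)-5,8-dihydroxy-6-methoxy-3,4-dihydronaphthalen-2(1H)-one (one enantiomer drawn) | COc1cc(O)c2CC(=O)C[C@H](c3ccc(OC)c(OC)c3)c2c1O
F7 | step 2 | 8-(3,4-dimethoxyphenyl)-6-hydroxy-2-methoxynaphthalene-1,4-dione | COC1=CC(=O)c2cc(O)cc(-c3ccc(OC)c(OC)c3)c2C1=O
F8 | step 1 | (E)-4-(3,4-dimethoxyphenyl)but-3-en-2-one (purchased) | CC(=O)/C=C/c1ccc(OC)c(OC)c1
F9 | step 1 | 4-[(1E)-3,3-dimethoxybut-1-en-1-yl]-1,2-dimethoxybenzene | COC(C)(OC)/C=C/c1ccc(OC)c(OC)c1
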